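**Strategy.** Ring A (C1–OMe, C2–H, C3–OH, C4 and C6 4‑hydroxybenzyl, C5 the CH2CH2 link to ring B) is assembled last by a Danheiser benzannulation. Photolysis of an α‑diazo enone that already carries both benzyl arms and the ring B ethyl chain gives a vinylketene, which adds methoxyacetylene and rearranges to the pentasubstituted phenol. This one operation closes ring A, makes C5–C6, C6–C1, C2–C3 and C3–C4, and fixes the meta OMe/OH pattern around C2–H through the bonding of the two partners. The diazo enone comes from a ring B propylphosphonate by ester acylation, Horner–Wadsworth–Emmons olefination and diazo transfer. Four benzyl ethers mask the other phenols until a final hydrogenolysis.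

Key step: step 11

Remark on the chemistry: the target is achiral, so the stereocentres that appear in passing (diarylcarbinol, ketophosphonate, trifluoroacetyl diketone, vinylcyclobutenone, cyclohexadienone) are racemic and are all destroyed; 4‑(benzyloxy)benzaldehyde, 2‑[4‑(benzyloxy)phenyl]ethanol and diethyl allylphosphonate are taken as purchased.

**Step 1**
Reactants: 1 3,5‑dibromophenol
Product: 2 1‑(benzyloxy)‑3,5‑dibromobenzene
Conditions: BnBr (1.1 equiv), K2CO3, DMF, rt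
Reagents that add atoms: benzyl bromide, BrCc1ccccc1
Why: Williamson etherification of the phenoxide with benzyl bromide should be clean, since the aryl bromides are inert to K2CO3 in DMF.

**Step 2**
Reactants: 2 1‑(benzyloxy)‑3,5‑dibromobenzene; 3 4‑(benzyloxy)benzaldehyde
Product: 5 [3‑(benzyloxy)‑5‑bromophenyl][4‑(benzyloxy)phenyl]methanol, via aryllithium 4 (not isolated)
Conditions: n‑BuLi (1.0 equiv), Et2O, −78 °C; then 3, −78 → 0 °C; H2O
Reagents that add atoms: none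
Why: Bromine–lithium exchange at −78 °C should stop after one exchange because the aryllithium deactivates the second C–Br bond, and 1,2‑addition to the non‑enolisable aldehyde gives the racemic diarylcarbinol, whose stereocentre is removed in step 3.

**Step 3**
Reactants: 5 [3‑(benzyloxy)‑5‑bromophenyl][4‑(benzyloxy)phenyl]methanol
Product: 6 1‑(benzyloxy)‑3‑[4‑(benzyloxy)benzyl]‑5‑bromobenzene
Conditions: Et3SiH (3 equiv), CF3CO2H (5 equiv), CH2Cl2, 0 °C
Reagents that add atoms: none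
Why: Ionic hydrogenation (acid‑promoted ionisation to a benzhydryl cation stabilised by the para‑benzyloxy group, then hydride transfer from the silane) should deoxygenate the carbinol without touching the aryl bromide or, at 0 °C, the benzyl ethers.

**Step 4**
Reactants: 6 1‑(benzyloxy)‑3‑[4‑(benzyloxy)benzyl]‑5‑bromobenzene; 7 diethyl allylphosphonate
Product: 9 diethyl (3‑{3‑(benzyloxy)‑5‑[4‑(benzyloxy)benzyl]phenyl}propyl)phosphonate, via alkylborane 8 (not isolated)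
Conditions: 7, 9‑BBN (1.2 equiv), THF, 0 °C → rt; then 6, PdCl2(dppf) (5 mol %), aq. K3PO4, DMF, 60 °C
Reagents that add atoms: none
Why: Anti‑Markovnikov hydroboration of the terminal alkene with 9‑BBN followed by B‑alkyl Suzuki–Miyaura coupling with the aryl bromide should install the three‑carbon phosphonate chain in one pot, the phosphonate ester and benzyl ethers being inert.

**Step 5**
Reactants: 10 methyl 3‑(4‑hydroxyphenyl)propanoate
Product: 11 methyl 3‑[4‑(benzyloxy)phenyl]propanoate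
Conditions: BnBr (1.1 equiv), K2CO3, acetone, reflux
Reagents that add atoms: benzyl bromide, BrCc1ccccc1
Why: Williamson etherification of the phenol, which the methyl ester survives under anhydrous carbonate conditions.

**Step 6**
Reactants: 9 diethyl (3‑{3‑(benzyloxy)‑5‑[4‑(benzyloxy)benzyl]phenyl}propyl)phosphonate; 11 methyl 3‑[4‑(benzyloxy)phenyl]propanoate
Product: 12 diethyl (1‑{3‑(benzyloxy)‑5‑[4‑(benzyloxy)benzyl]phenyl}‑6‑[4‑(benzyloxy)phenyl]‑4‑oxohexan‑3‑yl)phosphonate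
Conditions: LiN(iPr)2 (2.2 equiv) added to 9 + 11 (1.1 equiv), THF, 0 °C; then 1 M HCl
Reagents that add atoms: none
Why: Claisen‑type acylation of the α‑lithiated alkylphosphonate by the ester should give the α‑substituted β‑ketophosphonate directly (no alkylation with an elimination‑prone 2‑arylethyl halide is needed), the second equivalent of base holding the product as its enolate against over‑addition; the new stereocentre is racemic and disappears in step 8.

**Step 7**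
Reactants: 13 2‑[4‑(benzyloxy)phenyl]ethanol
Product: 14 [4‑(benzyloxy)phenyl]acetaldehyde
Conditions: Dess–Martin periodinane (1.2 equiv), CH2Cl2, 0 °C → rt; used at once
Reagents that add atoms: none
Why: Dess–Martin oxidation under neutral conditions should deliver the enolisable arylacetaldehyde without over‑oxidation or aldol condensation.

**Step 8**
Reactants: 12 diethyl (1‑{3‑(benzyloxy)‑5‑[4‑(benzyloxy)benzyl]phenyl}‑6‑[4‑(benzyloxy)phenyl]‑4‑oxohexan‑3‑yl)phosphonate; 14 [4‑(benzyloxy)phenyl]acetaldehyde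
Product: 15 (E)‑1,6‑bis[4‑(benzyloxy)phenyl]‑4‑(2‑{3‑(benzyloxy)‑5‑[4‑(benzyloxy)benzyl]phenyl}ethyl)hex‑4‑en‑3‑one
Conditions: Ba(OH)2·8H2O (0.8 equiv), THF/H2O (40:1), 0 °C → rt; 14 (1.5 equiv) added slowly
Reagents that add atoms: none
Why: Horner–Wadsworth–Emmons olefination of the α‑substituted β‑ketophosphonate under mild Ba(OH)2 activation should place the alkene regiospecifically and mainly as the E isomer, and the alkene geometry does not change the product of step 11.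

**Step 9**
Reactants: 15 (E)‑1,6‑bis[4‑(benzyloxy)phenyl]‑4‑(2‑{3‑(benzyloxy)‑5‑[4‑(benzyloxy)benzyl]phenyl}ethyl)hex‑4‑en‑3‑one
Product: 18 (E)‑2‑diazo‑1,6‑bis[4‑(benzyloxy)phenyl]‑4‑(2‑{3‑(benzyloxy)‑5‑[4‑(benzyloxy)benzyl]phenyl}ethyl)hex‑4‑en‑3‑one, via lithium enolate 16 (not isolated), via trifluoroacetyl diketone 17 (not isolated)
Conditions: LiN(SiMe3)2 (1.1 equiv), THF, −78 °C; CF3CO2CH2CF3 (1.2 equiv), −78 °C; 5% HCl wash; then MsN3 (1.5 equiv), Et3N (1.5 equiv), H2O (1 equiv), MeCN, rt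
Reagents that add atoms: methanesulfonyl azide, CS(=O)(=O)N=[N+]=[N-]
Why: Detrifluoroacetylative diazo transfer, in which kinetic α′‑deprotonation of the enone (the γ‑CH2 of the E‑alkene lies away from the lithium‑bound carbonyl), Claisen trifluoroacetylation of that carbon and Regitz‑type diazo transfer with loss of the trifluoroacetyl group to the sulfonamide should give the α′‑diazo enone without moving the alkene.

**Step 10**
Reactants: 19 chloroacetaldehyde dimethyl acetal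
Product: 21 methoxyacetylene, via sodium methoxyacetylide 20 (not isolated)
Conditions: NaNH2 (3.1 equiv), liquid NH3, −33 °C; then cold saturated aq. NaCl, −70 °C → rt; distilled (bp about 23 °C) into cold ClCH2CH2Cl
Reagents that add atoms: none
Why: Two successive eliminations (HCl, then methanol) by sodium amide give the sodium alkoxyacetylide, which brine protonates, the standard preparation of alkoxyacetylenes.

**Step 11**
Reactants: 18 (E)‑2‑diazo‑1,6‑bis[4‑(benzyloxy)phenyl]‑4‑(2‑{3‑(benzyloxy)‑5‑[4‑(benzyloxy)benzyl]phenyl}ethyl)hex‑4‑en‑3‑one; 21 methoxyacetylene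
Product: 26 2,4‑bis[4‑(benzyloxy)benzyl]‑3‑(2‑{3‑(benzyloxy)‑5‑[4‑(benzyloxy)benzyl]phenyl}ethyl)‑5‑methoxyphenol, via vinylketene 22 (not isolated), via vinylcyclobutenone 23 (not isolated), via dienylketene 24 (not isolated), via cyclohexadienone 25 (not isolated)
Conditions: 21 (4 equiv), degassed ClCH2CH2Cl (0.2 M), hν 365 nm (LED, closed FEP flow coil), 10 °C; excess 21 purged with N2; then 80 °C, sealed tube
Reagents that add atoms: none
Why: Excitation of the diazo ketone expels N2 and the alkenyl group shifts from the carbonyl carbon to the former diazo carbon (photochemical Wolff rearrangement, making C5–C6) to give vinylketene 22, whose ketene C=C adds the ynol ether in a (2+2) cycloaddition (making C6–C1 and C2–C3) to give 4‑vinylcyclobutenone 23. On warming, 23 opens by 4π electrocyclic cleavage to dienylketene 24, which closes by 6π electrocyclization to dienone 25 and enolises to phenol 26. The closest known reaction type is the second‑generation Danheiser benzannulation of α′‑diazo enones with heteroatom‑substituted alkynes. Ring A is closed by the thermal disrotatory 6π electrocyclization of the dienylketene, which forms C3–C4 after the (2+2)/4π sequence has inserted the two alkyne carbons. No stereocentre survives, because the quaternary carbon of 23 and the sp3 carbon of 25 are racemic and are lost on aromatisation. The selectivity needed is the regiochemistry of the (2+2) step, secured because the electron‑rich CH terminus of methoxyacetylene bonds to the electrophilic ketene carbonyl carbon so that C2–H lies between C1–OMe and C3–OH, while 365 nm light excites only the diazo ketone (the benzyl aryl ethers absorb below 300 nm) and the E‑alkene keeps its allylic CH2 away from the ketene.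

**Step 12**
Reactants: 26 2,4‑bis[4‑(benzyloxy)benzyl]‑3‑(2‑{3‑(benzyloxy)‑5‑[4‑(benzyloxy)benzyl]phenyl}ethyl)‑5‑methoxyphenol
Product: 27 3‑{2‑[3‑hydroxy‑5‑(4‑hydroxybenzyl)phenyl]ethyl}‑2,4‑bis(4‑hydroxybenzyl)‑5‑methoxyphenol (CNP0204120.0)
Conditions: H2 (1 atm), Pd/C (10 wt %), EtOAc/MeOH, rt
Reagents that add atoms: none
Why: Catalytic hydrogenolysis should cleave the four aryl benzyl ethers while the diarylmethane and bibenzyl C–C bonds, the aryl methyl ether and the arenes stay intact at 1 atm and room temperature.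

**Compound list**

1 | 3,5‑dibromophenol | Oc1cc(Br)cc(Br)c1 | starting material
2 | 1‑(benzyloxy)‑3,5‑dibromobenzene | Brc1cc(Br)cc(OCc2ccccc2)c1 | intermediate
3 | 4‑(benzyloxy)benzaldehyde | O=Cc1ccc(OCc2ccccc2)cc1 | starting material
4 | [3‑(benzyloxy)‑5‑bromophenyl]lithium (not isolated) | [Li]c1cc(Br)cc(OCc2ccccc2)c1 | intermediate
5 | [3‑(benzyloxy)‑5‑bromophenyl][4‑(benzyloxy)phenyl]methanol (racemic) | OC(c1ccc(OCc2ccccc2)cc1)c1cc(Br)cc(OCc2ccccc2)c1 | intermediate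
6 | 1‑(benzyloxy)‑3‑[4‑(benzyloxy)benzyl]‑5‑bromobenzene | Brc1cc(Cc2ccc(OCc3ccccc3)cc2)cc(OCc2ccccc2)c1 | intermediate
7 | diethyl allylphosphonate | C=CCP(=O)(OCC)OCC | starting material
8 | diethyl [3‑(9‑borabicyclo[3.3.1]nonan‑9‑yl)propyl]phosphonate (not isolated) | CCOP(=O)(CCCB1C2CCCC1CCC2)OCC | intermediate
9 | diethyl (3‑{3‑(benzyloxy)‑5‑[4‑(benzyloxy)benzyl]phenyl}propyl)phosphonate | CCOP(=O)(CCCc1cc(OCc2ccccc2)cc(Cc2ccc(OCc3ccccc3)cc2)c1)OCC | intermediate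
10 | methyl 3‑(4‑hydroxyphenyl)propanoate | COC(=O)CCc1ccc(O)cc1 | starting material
11 | methyl 3‑[4‑(benzyloxy)phenyl]propanoate | COC(=O)CCc1ccc(OCc2ccccc2)cc1 | intermediate
12 | diethyl (1‑{3‑(benzyloxy)‑5‑[4‑(benzyloxy)benzyl]phenyl}‑6‑[4‑(benzyloxy)phenyl]‑4‑oxohexan‑3‑yl)phosphonate (racemic) | CCOP(=O)(OCC)C(CCc1cc(OCc2ccccc2)cc(Cc2ccc(OCc3ccccc3)cc2)c1)C(=O)CCc1ccc(OCc2ccccc2)cc1 | intermediate
13 | 2‑[4‑(benzyloxy)phenyl]ethanol | OCCc1ccc(OCc2ccccc2)cc1 | starting material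
14 | [4‑(benzyloxy)phenyl]acetaldehyde | O=CCc1ccc(OCc2ccccc2)cc1 | intermediate
15 | (E)‑1,6‑bis[4‑(benzyloxy)phenyl]‑4‑(2‑{3‑(benzyloxy)‑5‑[4‑(benzyloxy)benzyl]phenyl}ethyl)hex‑4‑en‑3‑one | O=C(CCc1ccc(OCc2ccccc2)cc1)/C(CCc1cc(OCc2ccccc2)cc(Cc2ccc(OCc3ccccc3)cc2)c1)=C/Cc1ccc(OCc2ccccc2)cc1 | intermediate
16 | lithium α′‑enolate of 15 (enolate geometry open; not isolated) | [Li]OC(=CCc1ccc(OCc2ccccc2)cc1)/C(CCc1cc(OCc2ccccc2)cc(Cc2ccc(OCc3ccccc3)cc2)c1)=C/Cc1ccc(OCc2ccccc2)cc1 | intermediate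
17 | (E)‑1,6‑bis[4‑(benzyloxy)phenyl]‑4‑(2‑{3‑(benzyloxy)‑5‑[4‑(benzyloxy)benzyl]phenyl}ethyl)‑2‑(trifluoroacetyl)hex‑4‑en‑3‑one (racemic; not isolated) | O=C(C(Cc1ccc(OCc2ccccc2)cc1)C(=O)C(F)(F)F)/C(CCc1cc(OCc2ccccc2)cc(Cc2ccc(OCc3ccccc3)cc2)c1)=C/Cc1ccc(OCc2ccccc2)cc1 | intermediate
18 | (E)‑2‑diazo‑1,6‑bis[4‑(benzyloxy)phenyl]‑4‑(2‑{3‑(benzyloxy)‑5‑[4‑(benzyloxy)benzyl]phenyl}ethyl)hex‑4‑en‑3‑one | [N-]=[N+]=C(Cc1ccc(OCc2ccccc2)cc1)C(=O)/C(CCc1cc(OCc2ccccc2)cc(Cc2ccc(OCc3ccccc3)cc2)c1)=C/Cc1ccc(OCc2ccccc2)cc1 | intermediate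
19 | chloroacetaldehyde dimethyl acetal (2‑chloro‑1,1‑dimethoxyethane) | COC(CCl)OC | starting material
20 | sodium methoxyacetylide (not isolated) | [Na]C#COC | intermediate
21 | methoxyacetylene | COC#C | intermediate
22 | (E)‑2‑[4‑(benzyloxy)benzyl]‑5‑[4‑(benzyloxy)phenyl]‑3‑(2‑{3‑(benzyloxy)‑5‑[4‑(benzyloxy)benzyl]phenyl}ethyl)penta‑1,3‑dien‑1‑one (vinylketene; not isolated) | O=C=C(Cc1ccc(OCc2ccccc2)cc1)/C(CCc1cc(OCc2ccccc2)cc(Cc2ccc(OCc3ccccc3)cc2)c1)=C/Cc1ccc(OCc2ccccc2)cc1 | intermediate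
23 | 4‑[4‑(benzyloxy)benzyl]‑3‑methoxy‑4‑[(E)‑1‑[4‑(benzyloxy)phenyl]‑5‑{3‑(benzyloxy)‑5‑[4‑(benzyloxy)benzyl]phenyl}pent‑2‑en‑3‑yl]cyclobut‑2‑en‑1‑one (racemic; not isolated) | COC1=CC(=O)C1(Cc1ccc(OCc2ccccc2)cc1)/C(CCc1cc(OCc2ccccc2)cc(Cc2ccc(OCc3ccccc3)cc2)c1)=C/Cc1ccc(OCc2ccccc2)cc1 | intermediate
24 | 4‑[4‑(benzyloxy)benzyl]‑7‑[4‑(benzyloxy)phenyl]‑5‑(2‑{3‑(benzyloxy)‑5‑[4‑(benzyloxy)benzyl]phenyl}ethyl)‑3‑methoxyhepta‑1,3,5‑trien‑1‑one (dienylketene, ketenyl CH and alkenyl group cis on C3=C4, C5=C6 E; not isolated) | O=C=C/C(OC)=C(\C(CCc1cc(OCc2ccccc2)cc(Cc2ccc(OCc3ccccc3)cc2)c1)=C\Cc1ccc(OCc2ccccc2)cc1)Cc1ccc(OCc2ccccc2)cc1 | intermediate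
25 | 4,6‑bis[4‑(benzyloxy)benzyl]‑5‑(2‑{3‑(benzyloxy)‑5‑[4‑(benzyloxy)benzyl]phenyl}ethyl)‑3‑methoxycyclohexa‑2,4‑dien‑1‑one (racemic; not isolated) | COC1=CC(=O)C(Cc2ccc(OCc3ccccc3)cc2)C(CCc2cc(OCc3ccccc3)cc(Cc3ccc(OCc4ccccc4)cc3)c2)=C1Cc1ccc(OCc2ccccc2)cc1 | intermediate
26 | 2,4‑bis[4‑(benzyloxy)benzyl]‑3‑(2‑{3‑(benzyloxy)‑5‑[4‑(benzyloxy)benzyl]phenyl}ethyl)‑5‑methoxyphenol | COc1cc(O)c(Cc2ccc(OCc3ccccc3)cc2)c(CCc2cc(OCc3ccccc3)cc(Cc3ccc(OCc4ccccc4)cc3)c2)c1Cc1ccc(OCc2ccccc2)cc1 | intermediate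
27 | 3‑{2‑[3‑hydroxy‑5‑(4‑hydroxybenzyl)phenyl]ethyl}‑2,4‑bis(4‑hydroxybenzyl)‑5‑methoxyphenol (CNP0204120.0) | COc1cc(O)c(Cc2ccc(O)cc2)c(CCc2cc(O)cc(Cc3ccc(O)cc3)c2)c1Cc1ccc(O)cc1 | target

**Step count.** Total: 12 steps. Longest linear sequence: 9 steps (1, 2, 3, 4, 6, 8, 9, 11, 12).

**Steps most likely to fail**

1. Step 11. The carbene formed from this fully substituted, acyclic diazo ketone may undergo 1,2‑hydrogen shift from the neighbouring benzylic CH2 faster than the alkenyl group migrates. The ketene that does form may also dimerise or acylate the product phenol if capture by the volatile alkyne is slow. The fallback introduces the C6 benzyl arm after the ring is made, because terminal diazo ketones are the most reliable substrates for the Wolff step. It sets out from phosphonate 9. Acylation with ethyl acetate (LiN(iPr)2, THF, 0 °C) should give diethyl (1‑{3‑(benzyloxy)‑5‑[4‑(benzyloxy)benzyl]phenyl}‑4‑oxopentan‑3‑yl)phosphonate F1. Olefination with aldehyde 14 (Ba(OH)2·8H2O, wet THF) should give (E)‑5‑[4‑(benzyloxy)phenyl]‑3‑(2‑{3‑(benzyloxy)‑5‑[4‑(benzyloxy)benzyl]phenyl}ethyl)pent‑3‑en‑2‑one F2. Diazo transfer under the conditions of step 9 should give (E)‑1‑diazo‑5‑[4‑(benzyloxy)phenyl]‑3‑(2‑{3‑(benzyloxy)‑5‑[4‑(benzyloxy)benzyl]phenyl}ethyl)pent‑3‑en‑2‑one F3. Irradiation with 21 and heating as in step 11 should give 2‑[4‑(benzyloxy)benzyl]‑3‑(2‑{3‑(benzyloxy)‑5‑[4‑(benzyloxy)benzyl]phenyl}ethyl)‑5‑methoxyphenol F4, in which C6 still carries hydrogen. Bromination para to the free hydroxyl (N‑bromosuccinimide, CH2Cl2, −78 °C) should give 4‑bromo‑2‑[4‑(benzyloxy)benzyl]‑3‑(2‑{3‑(benzyloxy)‑5‑[4‑(benzyloxy)benzyl]phenyl}ethyl)‑5‑methoxyphenol F5. Negishi coupling with [4‑(benzyloxy)benzyl]zinc chloride F6 (from 4‑(benzyloxy)benzyl chloride, Zn dust and LiCl in THF, used in excess to absorb the phenol proton; Pd(OAc)2, SPhos, THF, 50 °C) comes back to the route at 26.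

2. Step 8. The enolisable arylacetaldehyde may self‑condense under base, and the new double bond may drift out of conjugation with the ketone towards the styrene position. The fallback forms the trisubstituted alkene under neutral conditions and sets out from ketophosphonate 12. Olefination with aqueous formaldehyde (K2CO3, THF/H2O, rt), a non‑enolisable aldehyde, should give 1‑[4‑(benzyloxy)phenyl]‑4‑(2‑{3‑(benzyloxy)‑5‑[4‑(benzyloxy)benzyl]phenyl}ethyl)pent‑4‑en‑3‑one F7. Cross‑metathesis of F7 with 1‑allyl‑4‑(benzyloxy)benzene F8 (from 4‑allylphenol, BnBr, K2CO3), using second‑generation Hoveyda–Grubbs catalyst (5 mol %) with 1,4‑benzoquinone in CH2Cl2 at 40 °C, comes back to the route at 15.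

3. Step 9. Deprotonation at the benzylic, vinylogous γ‑CH2 may compete with α′‑enolisation, so that the alkene migrates or the wrong carbon is acylated. The fallback places the diazo group before the alkene exists and sets out from ketophosphonate 12. The dianion of 12 (NaH, then n‑BuLi, THF, 0 → −78 °C) is trifluoroacetylated at the terminal α′‑carbon with CF3CO2CH2CF3 to give diethyl (1‑{3‑(benzyloxy)‑5‑[4‑(benzyloxy)benzyl]phenyl}‑5‑[4‑(benzyloxy)benzyl]‑7,7,7‑trifluoro‑4,6‑dioxoheptan‑3‑yl)phosphonate F9. Diazo transfer (MsN3, Et3N, MeCN) should give diethyl (5‑diazo‑1‑{3‑(benzyloxy)‑5‑[4‑(benzyloxy)benzyl]phenyl}‑6‑[4‑(benzyloxy)phenyl]‑4‑oxohexan‑3‑yl)phosphonate F10. Horner–Wadsworth–Emmons olefination of F10 with aldehyde 14 (Ba(OH)2·8H2O, wet THF), a reaction type established for diazo‑bearing ketophosphonates, comes back to the route at 18, so the enone never meets a strong base.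

**Further compounds**

F1 | step 11 | diethyl (1‑{3‑(benzyloxy)‑5‑[4‑(benzyloxy)benzyl]phenyl}‑4‑oxopentan‑3‑yl)phosphonate | CCOP(=O)(OCC)C(CCc1cc(OCc2ccccc2)cc(Cc2ccc(OCc3ccccc3)cc2)c1)C(C)=O
F2 | step 11 | (E)‑5‑[4‑(benzyloxy)phenyl]‑3‑(2‑{3‑(benzyloxy)‑5‑[4‑(benzyloxy)benzyl]phenyl}ethyl)pent‑3‑en‑2‑one | CC(=O)/C(CCc1cc(OCc2ccccc2)cc(Cc2ccc(OCc3ccccc3)cc2)c1)=C/Cc1ccc(OCc2ccccc2)cc1
F3 | step 11 | (E)‑1‑diazo‑5‑[4‑(benzyloxy)phenyl]‑3‑(2‑{3‑(benzyloxy)‑5‑[4‑(benzyloxy)benzyl]phenyl}ethyl)pent‑3‑en‑2‑one | [N-]=[N+]=CC(=O)/C(CCc1cc(OCc2ccccc2)cc(Cc2ccc(OCc3ccccc3)cc2)c1)=C/Cc1ccc(OCc2ccccc2)cc1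
F4 | step 11 | 2‑[4‑(benzyloxy)benzyl]‑3‑(2‑{3‑(benzyloxy)‑5‑[4‑(benzyloxy)benzyl]phenyl}ethyl)‑5‑methoxyphenol | COc1cc(O)c(Cc2ccc(OCc3ccccc3)cc2)c(CCc2cc(OCc3ccccc3)cc(Cc3ccc(OCc4ccccc4)cc3)c2)c1
F5 | step 11 | 4‑bromo‑2‑[4‑(benzyloxy)benzyl]‑3‑(2‑{3‑(benzyloxy)‑5‑[4‑(benzyloxy)benzyl]phenyl}ethyl)‑5‑methoxyphenol | COc1cc(O)c(Cc2ccc(OCc3ccccc3)cc2)c(CCc2cc(OCc3ccccc3)cc(Cc3ccc(OCc4ccccc4)cc3)c2)c1Br
F6 | step 11 | [4‑(benzyloxy)benzyl]zinc chloride | Cl[Zn]Cc1ccc(OCc2ccccc2)cc1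
F7 | step 8 | 1‑[4‑(benzyloxy)phenyl]‑4‑(2‑{3‑(benzyloxy)‑5‑[4‑(benzyloxy)benzyl]phenyl}ethyl)pent‑4‑en‑3‑one | C=C(CCc1cc(OCc2ccccc2)cc(Cc2ccc(OCc3ccccc3)cc2)c1)C(=O)CCc1ccc(OCc2ccccc2)cc1
F8 | step 8 | 1‑allyl‑4‑(benzyloxy)benzene | C=CCc1ccc(OCc2ccccc2)cc1
F9 | step 9 | diethyl (1‑{3‑(benzyloxy)‑5‑[4‑(benzyloxy)benzyl]phenyl}‑5‑[4‑(benzyloxy)benzyl]‑7,7,7‑trifluoro‑4,6‑dioxoheptan‑3‑yl)phosphonate | CCOP(=O)(OCC)C(CCc1cc(OCc2ccccc2)cc(Cc2ccc(OCc3ccccc3)cc2)c1)C(=O)C(Cc1ccc(OCc2ccccc2)cc1)C(=O)C(F)(F)F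
F10 | step 9 | diethyl (5‑diazo‑1‑{3‑(benzyloxy)‑5‑[4‑(benzyloxy)benzyl]phenyl}‑6‑[4‑(benzyloxy)phenyl]‑4‑oxohexan‑3‑yl)phosphonate | CCOP(=O)(OCC)C(CCc1cc(OCc2ccccc2)cc(Cc2ccc(OCc3ccccc3)cc2)c1)C(=O)C(=[N+]=[N-])Cc1ccc(OCc2ccccc2)cc1
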